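**Retrosynthetic overview**
1. Target 23 ⇐ acetylation, desilylation and oxidation of macrocyclic diol 20 ⇐ Felkin–Anh reduction (sets C1) of ketone 19.
2. 19 ⇐ desulfonylation of 18 ⇐ ring-closing metathesis at C8=C9 of triene 17; the 13-membered ring is the only ring of the target and is closed in step 11.
3. 17 ⇐ C1–C2 union of aldehyde 11 with the sulfonyl carbanion of 15, made from (R)-linalool, which brings C7 and the E-C3=C4 alkene.
4. 11 ⇐ oxidative opening and mono-methylenation of cyclohexene 8, whose quaternary C13 is made by the key [2,3]-sigmatropic Wittig–Still rearrangement of cis-piperitol ether 5 (C13–C14 bond, 1,3-chirality transfer).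
5. 5 ⇐ (−)-menthone, which brings C10; its six-membered ring serves as a temporary template through step 4 and is cut in step 5.

Numbering used below: ring carbons C1 (acetoxy carbon) to C13 (quaternary carbon) as in the target; C14 is the formyl carbon. The target is (1S,7R,10S,13S) with 3E and 8E alkenes.
Assumption: (−)-menthone and (R)-(−)-linalool are bought in high enantiomeric purity.

**Step 1**
Reactants: 1 (−)-menthone [(2S,5R)-5-methyl-2-(propan-2-yl)cyclohexan-1-one]
Product: 3 (6S)-3-methyl-6-(propan-2-yl)cyclohex-2-en-1-one [(S)-piperitone], via silyl enol ether 2 (not isolated)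
Conditions: LiN(i-Pr)2, THF, −78 °C; Me3SiCl; then Pd(OAc)2, MeCN, rt
Reagents that add atoms: none
Why: Kinetic deprotonation at the ring methylene followed by Saegusa–Ito dehydrogenation of the silyl enol ether gives the enone and leaves the isopropyl-bearing stereocentre (future C10) untouched.

**Step 2**
Reactants: 3 (S)-piperitone
Product: 4 (1R,6S)-3-methyl-6-(propan-2-yl)cyclohex-2-en-1-ol [cis-piperitol]
Conditions: LiBH(s-Bu)3, THF, −78 °C
Reagents that add atoms: none
Why: The bulky hydride does a 1,2-reduction (the β,β-disubstituted enone resists conjugate reduction) from the face anti to the neighbouring isopropyl group, so the new carbinol is pseudoaxial and cis to isopropyl.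

**Step 3**
Reactants: 4 cis-piperitol
Product: 5 tributyl({[(1R,6S)-3-methyl-6-(propan-2-yl)cyclohex-2-en-1-yl]oxy}methyl)stannane
Conditions: KH, 18-crown-6 (cat.), THF, 0 °C; Bu3SnCH2I, rt
Reagents that add atoms: (iodomethyl)tributylstannane, CCCC[Sn](CCCC)(CCCC)CI
Why: Williamson etherification of the potassium alkoxide with the primary iodide installs the Wittig–Still precursor without touching a stereocentre.

**Step 4**
Reactants: 5 stannylmethyl ether
Product: 8 {[(1S,4S)-1-methyl-4-(propan-2-yl)cyclohex-2-en-1-yl]methoxy}tri(propan-2-yl)silane, via lithiomethyl ether 6 (not isolated), via lithium alkoxide 7 (not isolated)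
Conditions: n-BuLi, THF, −78 to −20 °C; then i-Pr3SiOTf, −78 to 0 °C
Reagents that add atoms: triisopropylsilyl trifluoromethanesulfonate, CC(C)[Si](C(C)C)(C(C)C)OS(=O)(=O)C(F)(F)F
Why: Tin–lithium exchange triggers the suprafacial [2,3]-sigmatropic Wittig–Still rearrangement, which delivers the CH2O carbon (C14) to the methyl-bearing alkene carbon on the face of the pseudoaxial C–O bond, so the quaternary C13 forms cis to isopropyl with the (S) configuration, and the alkoxide is silylated in the same flask.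

**Step 5**
Reactants: 8 cyclohexene silyl ether
Product: 10 (2R,5S)-2-methyl-5-(propan-2-yl)-2-({[tri(propan-2-yl)silyl]oxy}methyl)hexanedial, via cis-diol 9 (not isolated)
Conditions: OsO4 (2 mol %), NaIO4, 2,6-lutidine, 1,4-dioxane/H2O, rt
Reagents that add atoms: osmium tetroxide, O=[Os](=O)(=O)=O; sodium periodate, [Na+].[O-]I(=O)(=O)=O
Why: Lemieux–Johnson cleavage of the only alkene opens the template ring to the C1 and C9 aldehydes under buffered conditions that do not epimerise the α-stereocentre.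

**Step 6**
Reactants: 10 dialdehyde
Product: 11 (2R,5S)-2-methyl-5-(propan-2-yl)-2-({[tri(propan-2-yl)silyl]oxy}methyl)hept-6-enal
Conditions: Ph3PCH3Br, KN(SiMe3)2, THF, 0 °C; then 10 (1.0 equiv ylide), −78 to −40 °C
Reagents that add atoms: methyltriphenylphosphonium bromide, [Br-].C[P+](c1ccccc1)(c1ccccc1)c1ccccc1
Why: Wittig methylenation occurs at the aldehyde on the tertiary carbon, because the neopentyl aldehyde on quaternary C13 is much more hindered, and the low temperature protects the α-stereocentre.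

**Step 7**
Reactants: 12 (R)-(−)-linalool [(3R)-3,7-dimethylocta-1,6-dien-3-ol]
Product: 13 (2E,6R)-2,6-dimethylocta-2,7-diene-1,6-diol
Conditions: SeO2 (cat.), t-BuOOH, salicylic acid (cat.), CH2Cl2, rt
Reagents that add atoms: selenium dioxide, O=[Se]=O; tert-butyl hydroperoxide, CC(C)(C)OO
Why: The SeO2 allylic oxidation (ene reaction then [2,3] shift) hydroxylates only the E-methyl of the trisubstituted alkene, so the E geometry of the future C3=C4 bond and the C7 stereocentre are kept.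

**Step 8**
Reactants: 13 allylic diol
Product: 15 (3R,6E)-8-(benzenesulfonyl)-3,7-dimethylocta-1,6-dien-3-ol, via allylic chloride 14 (not isolated)
Conditions: N-chlorosuccinimide, Me2S, CH2Cl2, −20 to 0 °C; then PhSO2Na, Bu4NI (cat.), DMF, rt
Reagents that add atoms: sodium benzenesulfinate, [Na+].[O-]S(=O)c1ccccc1
Why: Corey–Kim chlorination converts only the primary allylic alcohol, and SN2 displacement by sulfinate gives the E-allylic sulfone while the tertiary alcohol is untouched.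

**Step 9**
Reactants: 15 allylic sulfone; 11 aldehyde
Product: 16 (3R,6E,10R,13S)-8-(benzenesulfonyl)-3,7,10-trimethyl-13-(propan-2-yl)-10-({[tri(propan-2-yl)silyl]oxy}methyl)pentadeca-1,6,14-triene-3,9-diol (mixture of epimers at C8 and C9)
Conditions: 15, n-BuLi (2.1 equiv), THF, −78 °C; then 11; AcOH/H2O quench at −78 °C
Reagents that add atoms: none
Why: The α-sulfonyl carbanion adds to the aldehyde through its α-carbon, so the C1–C2 bond forms without allylic transposition, and the two new stereocentres are erased in steps 10 and 12.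

**Step 10**
Reactants: 16 β-hydroxy sulfone
Product: 17 (3S,6R,9E,13R)-8-(benzenesulfonyl)-13-hydroxy-6,9,13-trimethyl-3-(propan-2-yl)-6-({[tri(propan-2-yl)silyl]oxy}methyl)pentadeca-1,9,14-trien-7-one (epimers at C8)
Conditions: Dess–Martin periodinane, NaHCO3, CH2Cl2, rt
Reagents that add atoms: none
Why: Dess–Martin oxidation converts the secondary carbinol to the β-keto sulfone and cannot touch the tertiary alcohol or the alkenes.

**Step 11**
Reactants: 17 β-keto sulfone triene
Product: 18 (3E,7R,8E,10S,13R)-2-(benzenesulfonyl)-7-hydroxy-3,7,13-trimethyl-10-(propan-2-yl)-13-({[tri(propan-2-yl)silyl]oxy}methyl)cyclotrideca-3,8-dien-1-one (epimers at C2)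
Conditions: second-generation Grubbs catalyst RuCl2(=CHPh)(PCy3)(H2IMes) (10 mol %), CH2Cl2 (1 mM), 40 °C
Reagents that add atoms: none
Why: Ring-closing metathesis of the two vinyl groups gives the 13-membered ring with the E-C8=C9 alkene (flanked by a quaternary carbinol and a branched carbon), while the branched keto-sulfone substituent on C3 blocks the competing five-membered closure onto the trisubstituted alkene.

**Step 12**
Reactants: 18 macrocyclic β-keto sulfone
Product: 19 (3E,7R,8E,10S,13R)-7-hydroxy-3,7,13-trimethyl-10-(propan-2-yl)-13-({[tri(propan-2-yl)silyl]oxy}methyl)cyclotrideca-3,8-dien-1-one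
Conditions: aluminium amalgam Al(Hg), THF/H2O (9:1), 0 °C to rt
Reagents that add atoms: none
Why: Reductive desulfonylation of the β-keto sulfone goes through the enolate, which is protonated at C2, so the sulfone is replaced by hydrogen without moving the C3=C4 alkene.

**Step 13**
Reactants: 19 macrocyclic ketone
Product: 20 (1S,3E,7R,8E,10S,13R)-3,7,13-trimethyl-10-(propan-2-yl)-13-({[tri(propan-2-yl)silyl]oxy}methyl)cyclotrideca-3,8-diene-1,7-diol
Conditions: LiBH(s-Bu)3, THF, −78 °C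
Reagents that add atoms: none
Why: In this non-chelating Felkin–Anh reduction the bulky silyloxymethyl branch on C13 sits anti to the incoming hydride, which passes over the methyl group and not the ring methylene, giving the (1S) carbinol; moderate selectivity is expected and the epimer is removed by chromatography.

**Step 14**
Reactants: 20 diol
Product: 21 (1S,3E,7R,8E,10S,13R)-7-hydroxy-3,7,13-trimethyl-10-(propan-2-yl)-13-({[tri(propan-2-yl)silyl]oxy}methyl)cyclotrideca-3,8-dien-1-yl acetate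
Conditions: Ac2O, Et3N, 4-(dimethylamino)pyridine (cat.), CH2Cl2, 0 °C to rt
Reagents that add atoms: acetic anhydride, CC(=O)OC(C)=O
Why: Nucleophilic-catalysed acylation esterifies the secondary alcohol while the tertiary allylic alcohol stays free under these mild conditions.

**Step 15**
Reactants: 21 silyl ether acetate
Product: 22 (1S,3E,7R,8E,10S,13R)-7-hydroxy-13-(hydroxymethyl)-3,7,13-trimethyl-10-(propan-2-yl)cyclotrideca-3,8-dien-1-yl acetate
Conditions: HF·pyridine, pyridine, THF, 0 °C to rt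
Reagents that add atoms: none
Why: Buffered acidic fluoride desilylation frees the primary alcohol without the 1,3-acetyl migration that basic fluoride could cause and without ionising the tertiary allylic alcohol.

**Step 16**
Reactants: 22 primary alcohol
Product: 23 (1S,3E,7R,8E,10S,13S)-13-formyl-7-hydroxy-3,7,13-trimethyl-10-(propan-2-yl)cyclotrideca-3,8-dien-1-yl acetate (target)
Conditions: Dess–Martin periodinane, NaHCO3, CH2Cl2, 0 °C to rt
Reagents that add atoms: none
Why: Dess–Martin oxidation gives the neopentyl aldehyde, which has no α-hydrogen and so cannot eliminate the β-acetate, while the tertiary alcohol is inert.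

**Compound list**
1 | (−)-menthone, (2S,5R)-5-methyl-2-(propan-2-yl)cyclohexan-1-one | CC(C)[C@@H]1CC[C@@H](C)CC1=O | starting material
2 | trimethyl{[(3R,6S)-3-methyl-6-(propan-2-yl)cyclohex-1-en-1-yl]oxy}silane | CC(C)[C@@H]1CC[C@@H](C)C=C1O[Si](C)(C)C | intermediate (not isolated)
3 | (S)-piperitone, (6S)-3-methyl-6-(propan-2-yl)cyclohex-2-en-1-one | CC1=CC(=O)[C@H](C(C)C)CC1 | intermediate
4 | cis-piperitol, (1R,6S)-3-methyl-6-(propan-2-yl)cyclohex-2-en-1-ol | CC1=C[C@H](O)[C@H](C(C)C)CC1 | intermediate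
5 | tributyl({[(1R,6S)-3-methyl-6-(propan-2-yl)cyclohex-2-en-1-yl]oxy}methyl)stannane | CC1=C[C@H](OC[Sn](CCCC)(CCCC)CCCC)[C@H](C(C)C)CC1 | intermediate
6 | ({[(1R,6S)-3-methyl-6-(propan-2-yl)cyclohex-2-en-1-yl]oxy}methyl)lithium | CC1=C[C@H](OC[Li])[C@H](C(C)C)CC1 | intermediate (not isolated)
7 | lithium [(1S,4S)-1-methyl-4-(propan-2-yl)cyclohex-2-en-1-yl]methanolate | [Li]OC[C@]1(C)C=C[C@H](C(C)C)CC1 | intermediate (not isolated)
8 | {[(1S,4S)-1-methyl-4-(propan-2-yl)cyclohex-2-en-1-yl]methoxy}tri(propan-2-yl)silane | CC(C)[Si](C(C)C)(C(C)C)OC[C@]1(C)C=C[C@H](C(C)C)CC1 | intermediate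
9 | (1S,2R,3R,6S)-3-methyl-6-(propan-2-yl)-3-({[tri(propan-2-yl)silyl]oxy}methyl)cyclohexane-1,2-diol | CC(C)[Si](C(C)C)(C(C)C)OC[C@]1(C)[C@@H](O)[C@@H](O)[C@H](C(C)C)CC1 | intermediate (not isolated)
10 | (2R,5S)-2-methyl-5-(propan-2-yl)-2-({[tri(propan-2-yl)silyl]oxy}methyl)hexanedial | CC(C)[Si](C(C)C)(C(C)C)OC[C@](C)(C=O)CC[C@@H](C(C)C)C=O | intermediate
11 | (2R,5S)-2-methyl-5-(propan-2-yl)-2-({[tri(propan-2-yl)silyl]oxy}methyl)hept-6-enal | CC(C)[Si](C(C)C)(C(C)C)OC[C@](C)(C=O)CC[C@@H](C(C)C)C=C | intermediate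
12 | (R)-(−)-linalool, (3R)-3,7-dimethylocta-1,6-dien-3-ol | CC(C)=CCC[C@@](C)(O)C=C | starting material
13 | (2E,6R)-2,6-dimethylocta-2,7-diene-1,6-diol | OC/C(C)=C/CC[C@@](C)(O)C=C | intermediate
14 | (3R,6E)-8-chloro-3,7-dimethylocta-1,6-dien-3-ol | ClC/C(C)=C/CC[C@@](C)(O)C=C | intermediate (not isolated)
15 | (3R,6E)-8-(benzenesulfonyl)-3,7-dimethylocta-1,6-dien-3-ol | O=S(=O)(C/C(C)=C/CC[C@@](C)(O)C=C)c1ccccc1 | intermediate
16 | (3R,6E,10R,13S)-8-(benzenesulfonyl)-3,7,10-trimethyl-13-(propan-2-yl)-10-({[tri(propan-2-yl)silyl]oxy}methyl)pentadeca-1,6,14-triene-3,9-diol, C8/C9 epimers | C=C[C@](C)(O)CC/C=C(\C)C(S(=O)(=O)c1ccccc1)C(O)[C@@](C)(CO[Si](C(C)C)(C(C)C)C(C)C)CC[C@@H](C(C)C)C=C | intermediate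
17 | (3S,6R,9E,13R)-8-(benzenesulfonyl)-13-hydroxy-6,9,13-trimethyl-3-(propan-2-yl)-6-({[tri(propan-2-yl)silyl]oxy}methyl)pentadeca-1,9,14-trien-7-one, C8 epimers | C=C[C@](C)(O)CC/C=C(\C)C(S(=O)(=O)c1ccccc1)C(=O)[C@@](C)(CO[Si](C(C)C)(C(C)C)C(C)C)CC[C@@H](C(C)C)C=C | intermediate
18 | (3E,7R,8E,10S,13R)-2-(benzenesulfonyl)-7-hydroxy-3,7,13-trimethyl-10-(propan-2-yl)-13-({[tri(propan-2-yl)silyl]oxy}methyl)cyclotrideca-3,8-dien-1-one, C2 epimers | O=C1C(S(=O)(=O)c2ccccc2)/C(C)=C/CC[C@@](C)(O)/C=C/[C@H](C(C)C)CC[C@]1(C)CO[Si](C(C)C)(C(C)C)C(C)C | intermediate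
19 | (3E,7R,8E,10S,13R)-7-hydroxy-3,7,13-trimethyl-10-(propan-2-yl)-13-({[tri(propan-2-yl)silyl]oxy}methyl)cyclotrideca-3,8-dien-1-one | O=C1C/C(C)=C/CC[C@@](C)(O)/C=C/[C@H](C(C)C)CC[C@]1(C)CO[Si](C(C)C)(C(C)C)C(C)C | intermediate
20 | (1S,3E,7R,8E,10S,13R)-3,7,13-trimethyl-10-(propan-2-yl)-13-({[tri(propan-2-yl)silyl]oxy}methyl)cyclotrideca-3,8-diene-1,7-diol | O[C@H]1C/C(C)=C/CC[C@@](C)(O)/C=C/[C@H](C(C)C)CC[C@]1(C)CO[Si](C(C)C)(C(C)C)C(C)C | intermediate
21 | (1S,3E,7R,8E,10S,13R)-7-hydroxy-3,7,13-trimethyl-10-(propan-2-yl)-13-({[tri(propan-2-yl)silyl]oxy}methyl)cyclotrideca-3,8-dien-1-yl acetate | CC(=O)O[C@H]1C/C(C)=C/CC[C@@](C)(O)/C=C/[C@H](C(C)C)CC[C@]1(C)CO[Si](C(C)C)(C(C)C)C(C)C | intermediate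
22 | (1S,3E,7R,8E,10S,13R)-7-hydroxy-13-(hydroxymethyl)-3,7,13-trimethyl-10-(propan-2-yl)cyclotrideca-3,8-dien-1-yl acetate | CC(=O)O[C@H]1C/C(C)=C/CC[C@@](C)(O)/C=C/[C@H](C(C)C)CC[C@]1(C)CO | intermediate
23 | (1S,3E,7R,8E,10S,13S)-13-formyl-7-hydroxy-3,7,13-trimethyl-10-(propan-2-yl)cyclotrideca-3,8-dien-1-yl acetate | CC(=O)O[C@H]1C/C(C)=C/CC[C@@](C)(O)/C=C/[C@H](C(C)C)CC[C@]1(C)C=O | target

**Step count**
Total: 16 steps. Longest linear sequence: 14 steps (steps 1–6 and 9–16 from 1); the linalool branch is steps 7–8.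

**The three steps most likely to fail**

Step 11 (ring-closing metathesis). The linalool-derived part of 17 is a 1,6-diene that can close to a cyclopentenol, and the macrocyclic alkene may form as an E/Z mixture. The fallback forms C8=C9 first by cross-metathesis, while the trisubstituted alkene is a conjugated and therefore inert enal, and closes the ring at C1–C2. It sets out from 11 and 13 and comes back at 18. MnO2 oxidation of 13 gives (2E,6R)-6-hydroxy-2,6-dimethylocta-2,7-dienal F4. Cross-metathesis of 11 with excess F4 using second-generation Hoveyda–Grubbs catalyst RuCl2(=CH-C6H4-2-O-i-Pr)(H2IMes) gives the E-configured dialdehyde F5. NaBH4/CeCl3 reduces only the conjugated aldehyde to the allylic alcohol F6. Corey–Kim chlorination gives the allylic chloride F7, and PhSO2Na gives the sulfone aldehyde F8. LiN(SiMe3)2 (2.2 equiv, THF, −78 °C, 1 mM) closes the ring by intramolecular sulfonyl-carbanion addition to the macrocyclic β-hydroxy sulfone F9. Dess–Martin oxidation of F9 returns to 18.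

Step 13 (C1 reduction). The α-quaternary centre offers only a methyl versus ring-methylene difference, so the Felkin–Anh selectivity may be low or reversed. The fallback replaces external delivery by hydroxyl-directed internal delivery. It sets out from 19 and comes back at 23. HF·pyridine gives the β-hydroxy ketone F10. Me4NBH(OAc)3 in MeCN/AcOH at −20 °C delivers hydride from boron bound to the C14 oxygen through a chair with the ring methylene anti to the carbonyl oxygen, giving the (1S) triol F11. TEMPO/PhI(OAc)2 oxidises only the primary alcohol to the hydroxy aldehyde F12. Ac2O/pyridine acetylates the secondary alcohol and gives 23.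

Step 6 (mono-methylenation of the dialdehyde). Bis-olefination or epimerisation next to the reacting aldehyde is possible. The fallback tells the two aldehydes apart by reduction and postpones the olefination until after fragment coupling. It sets out from 10 and comes back at 17. LiAlH(O-t-Bu)3 (1 equiv, THF, −78 °C) reduces only the less hindered aldehyde and gives the hydroxy aldehyde F1. Addition of the lithiated sulfone 15 (n-BuLi, one extra equivalent for the free hydroxyl) gives the triol sulfone F2. Dess–Martin periodinane oxidises both carbinols to the keto aldehyde F3. Excess Ph3P=CH2, which first converts the β-keto sulfone to its unreactive enolate, methylenates the aldehyde and gives 17.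

**Further compounds**
F1 | step 6 | (2R,5S)-5-(hydroxymethyl)-2,6-dimethyl-2-({[tri(propan-2-yl)silyl]oxy}methyl)heptanal | CC(C)[Si](C(C)C)(C(C)C)OC[C@](C)(C=O)CC[C@@H](C(C)C)CO
F2 | step 6 | (3R,6E,10R,13S)-8-(benzenesulfonyl)-13-(hydroxymethyl)-3,7,10,14-tetramethyl-10-({[tri(propan-2-yl)silyl]oxy}methyl)pentadeca-1,6-diene-3,9-diol, C8/C9 epimers | C=C[C@](C)(O)CC/C=C(\C)C(S(=O)(=O)c1ccccc1)C(O)[C@@](C)(CO[Si](C(C)C)(C(C)C)C(C)C)CC[C@@H](C(C)C)CO
F3 | step 6 | (2S,5R,8E,12R)-7-(benzenesulfonyl)-12-hydroxy-5,8,12-trimethyl-6-oxo-2-(propan-2-yl)-5-({[tri(propan-2-yl)silyl]oxy}methyl)tetradeca-8,13-dienal, C7 epimers | C=C[C@](C)(O)CC/C=C(\C)C(S(=O)(=O)c1ccccc1)C(=O)[C@@](C)(CO[Si](C(C)C)(C(C)C)C(C)C)CC[C@@H](C(C)C)C=O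
F4 | step 11 | (2E,6R)-6-hydroxy-2,6-dimethylocta-2,7-dienal | O=C/C(C)=C/CC[C@@](C)(O)C=C
F5 | step 11 | (2E,6R,7E,9S,12R)-6-hydroxy-2,6,12-trimethyl-9-(propan-2-yl)-12-({[tri(propan-2-yl)silyl]oxy}methyl)trideca-2,7-dienedial | O=C/C(C)=C/CC[C@@](C)(O)/C=C/[C@H](C(C)C)CC[C@@](C)(C=O)CO[Si](C(C)C)(C(C)C)C(C)C
F6 | step 11 | (2R,5S,6E,8R,11E)-8,13-dihydroxy-2,8,12-trimethyl-5-(propan-2-yl)-2-({[tri(propan-2-yl)silyl]oxy}methyl)trideca-6,11-dienal | OC/C(C)=C/CC[C@@](C)(O)/C=C/[C@H](C(C)C)CC[C@@](C)(C=O)CO[Si](C(C)C)(C(C)C)C(C)C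
F7 | step 11 | (2R,5S,6E,8R,11E)-13-chloro-8-hydroxy-2,8,12-trimethyl-5-(propan-2-yl)-2-({[tri(propan-2-yl)silyl]oxy}methyl)trideca-6,11-dienal | ClC/C(C)=C/CC[C@@](C)(O)/C=C/[C@H](C(C)C)CC[C@@](C)(C=O)CO[Si](C(C)C)(C(C)C)C(C)C
F8 | step 11 | (2R,5S,6E,8R,11E)-13-(benzenesulfonyl)-8-hydroxy-2,8,12-trimethyl-5-(propan-2-yl)-2-({[tri(propan-2-yl)silyl]oxy}methyl)trideca-6,11-dienal | O=S(=O)(C/C(C)=C/CC[C@@](C)(O)/C=C/[C@H](C(C)C)CC[C@@](C)(C=O)CO[Si](C(C)C)(C(C)C)C(C)C)c1ccccc1
F9 | step 11 | (3E,7R,8E,10S,13R)-2-(benzenesulfonyl)-3,7,13-trimethyl-10-(propan-2-yl)-13-({[tri(propan-2-yl)silyl]oxy}methyl)cyclotrideca-3,8-diene-1,7-diol, C1/C2 epimers | OC1C(S(=O)(=O)c2ccccc2)/C(C)=C/CC[C@@](C)(O)/C=C/[C@H](C(C)C)CC[C@]1(C)CO[Si](C(C)C)(C(C)C)C(C)C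
F10 | step 13 | (3E,7R,8E,10S,13R)-7-hydroxy-13-(hydroxymethyl)-3,7,13-trimethyl-10-(propan-2-yl)cyclotrideca-3,8-dien-1-one | O=C1C/C(C)=C/CC[C@@](C)(O)/C=C/[C@H](C(C)C)CC[C@]1(C)CO
F11 | step 13 | (1S,3E,7R,8E,10S,13R)-13-(hydroxymethyl)-3,7,13-trimethyl-10-(propan-2-yl)cyclotrideca-3,8-diene-1,7-diol | O[C@H]1C/C(C)=C/CC[C@@](C)(O)/C=C/[C@H](C(C)C)CC[C@]1(C)CO
F12 | step 13 | (1S,2S,4E,8R,9E,11S)-2,8-dihydroxy-1,4,8-trimethyl-11-(propan-2-yl)cyclotrideca-4,9-diene-1-carbaldehyde | O[C@H]1C/C(C)=C/CC[C@@](C)(O)/C=C/[C@H](C(C)C)CC[C@]1(C)C=O
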